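A ratio taken from a reading no larger than its own scatter can show a lag that isn't there: at 2.50 h the summer run reads 0.2% of isomer of the product A, with a scatter of 0.5 percentage points.

| flask | solid substrate | catalyst | remark | time |
|---|---|---|---|---|
| summer | 3 M | 1.5 mM | run made earlier |  |
| midnight | 3 M | 6 mM | run made earlier |  |
| flask | 3.0 M | 3.0 mM |  | 30 h |

| run | time / h | isomer of the product A / % | target / % |
|---|---|---|---|
| summer | 2.50 | 0.2 | 7.4 |
| summer | 4.00 | 1.7 | 12.3 |
| summer | 6.00 | 2.2 | 17.0 |
| summer | 10.0 | 2.5 | 20.3 |
| summer | 20.0 | 2.6 | 20.0 |
| summer | 30.0 | 2.7 | 21.7 |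
| midnight | 5.00 | 1.7 | 17.1 |
| midnight | 10.0 | 3.4 | 21.3 |
| midnight | 15.0 | 3.9 | 21.2 |
| midnight | 20.0 | 2.5 | 20.6 |
| midnight | 25.0 | 3.0 | 20.8 |
| midnight | 30.0 | 2.5 | 21.4 |

(standard deviation of a reading: 0.5 percentage points)
- ratio of isomer of the product A to target at 40 min
- ratio of isomer of the product A to target at 30 h

At the start none of the solid substrate is in solution, so the target and isomer of the product A that appear have come from the solid. In the rising part, the summer run, with 1.5 mM of catalyst, reads 17.0% of target at 6.00 h, and the midnight run, with 6 mM, reads 17.1% at 5.00 h. A factor of 4.00 in catalyst thus shortens the time by a factor of only 1.20, so the solid going into solution looks like the slow step, the rate-limiting step, and the catalysed change looks quick against that supply.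

If so, target and isomer of the product A rise in step, and dividing one gain by the other removes the clock. My own reckoning sums the readings up to 6.00 h and gets 0.108 for the rise ratio, the isomer of the product A gained per target gained, give or take 0.0186. At the end, from 20.0 h on, both runs read about level, and their readings at 20.0 h and 30.0 h give a ratio of 0.123. I therefore expect about 0.108 at 40 min and about 0.123 at 30 h.

The forecast differs early, giving 0.04 at 40 min and 0.128 at 30 h: “That favours formation from the target”.

The flask gives 0.120 at 40 min and 0.120 at 30 h. The early value is a factor of 3.00 above the forecast and 0.0120 above the rise ratio, which is inside its 0.0186.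

    isomer of the product B ⇌ starting material (k = 0.00180 s⁻¹)
    starting material + catalyst ⇌ target + catalyst, rate k2*[starting material]*[catalyst] forward; the back reaction follows from the equilibrium constant (K = 0.640, k = 0.0950 M⁻¹ s⁻¹)
    isomer of the product A ⇌ isomer of the product B (K = 18.0, k = 7.10 × 10⁻⁴ s⁻¹)
    target + catalyst ⇌ isomer of the product A + catalyst, rate k4*[catalyst]*[target] forward; the back reaction follows from the equilibrium constant (K = 0.120, k = 0.320 M⁻¹ s⁻¹)
    solid substrate ⇌ starting material, rate k5*(cs5 - [starting material]) while solid is left; crystals form when [starting material] > cs5 (solubility = 1.40 M, k = 1.50 × 10⁻⁴ s⁻¹)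

A further flask with 0.0012 M of catalyst, otherwise charged alike, is held against the same rise ratio of 0.108. At 30 h it stands at 0.120, inside the 0.0186. At 40 min it lies 0.0420 above the rise ratio, outside that margin, at 0.150.

All runs are simulated on assumed constants; scatter was added.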